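**Retrosynthetic overview**

1. Target 21 ⇐ global deprotection of the octa-protected trimer 19 (A = the dihydrobenzofuran with the catechol on C2; B = the dihydrobenzofuran with the styryl group on C6; C6 of A is bonded to C3 of B).
2. 19 ⇐ aryne 12 + (S,S)-oxirane 16, which closes the dihydrofuran ring of B (second ring formed); 16 ⇐ Shi epoxidation of the stilbene of 15.
3. 15 ⇐ aryne 12 + (R,R)-oxirane 5, which closes the dihydrofuran ring of A (first ring formed) by making its O1–C7a and C3a–C3 bonds together; all benzene rings are bought.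
4. Aryne precursor 11 (a masked resveratrol, used twice) ⇐ silyl triflate 6 by C–H borylation and oxidative Heck coupling with 10; oxirane 5 ⇐ Heck coupling of 2 with 3, then Shi epoxidation.
5. Enabling feature: in each dihydrobenzofuran the phenol oxygen on C4 of the benzo ring is ortho to C3a and meta to C7a, so as OMe on a 3-methoxyaryne it sends the oxirane oxygen to C7a and leaves the carbanion on C3a; the aryl on C3 has only meta oxygens, whereas the aryl on C2 has a para oxygen that is masked as an electron-poor mesylate, so the oxirane C–O bond at C3 is the one that ionises.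

Key step: step 7

Remark: the SMILES is read as trans-(2R,3R) for B and trans-(2S,3S) for A; both enantiomers of the fructose-type epoxidation ketone are taken as available catalysts.

**Step 1**
Reactants: 1 4-bromobenzene-1,2-diol
Product: 2 4-bromo-1,2-phenylene dimethanesulfonate
Conditions: MsCl (2.4 equiv), Et3N (3 equiv), CH2Cl2, 0 °C to rt
Reagents that add atoms: methanesulfonyl chloride, CS(=O)(=O)Cl
Why: O-sulfonylation of both phenols, which installs the electron-withdrawing masks that later keep the catechol-bearing benzylic carbon from ionising.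

**Step 2**
Reactants: 2 4-bromo-1,2-phenylene dimethanesulfonate; 3 1-ethenyl-3,5-dimethoxybenzene
Product: 4 4-[(E)-2-(3,5-dimethoxyphenyl)ethenyl]-1,2-phenylene dimethanesulfonate
Conditions: Pd(OAc)2 (2 mol%), P(o-tol)3 (5 mol%), Et3N, DMF, 100 °C
Reagents that add atoms: none
Why: Mizoroki–Heck arylation of the styrene by the electron-poor aryl bromide should give the E-stilbene through syn insertion and syn β-hydride elimination, with the aryl mesylates inert to this catalyst.

**Step 3**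
Reactants: 4 4-[(E)-2-(3,5-dimethoxyphenyl)ethenyl]-1,2-phenylene dimethanesulfonate
Product: 5 4-[(2R,3R)-3-(3,5-dimethoxyphenyl)oxiran-2-yl]-1,2-phenylene dimethanesulfonate
Conditions: D-fructose-derived Shi ketone (30 mol%), KHSO5 (as Oxone), K2CO3, Bu4NHSO4, MeCN/dimethoxymethane, aq. Na2B4O7 buffer, 0 °C
Reagents that add atoms: potassium peroxymonosulfate, [K+].[O-]S(=O)(=O)OO
Why: Shi asymmetric epoxidation, in which the chiral dioxirane transfers oxygen to the E-stilbene through the spiro transition state and sets both oxirane carbons as R under reagent control.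

**Step 4**
Reactants: 6 3-methoxy-2-(trimethylsilyl)phenyl trifluoromethanesulfonate
Product: 7 3-methoxy-5-(4,4,5,5-tetramethyl-1,3,2-dioxaborolan-2-yl)-2-(trimethylsilyl)phenyl trifluoromethanesulfonate
Conditions: [Ir(OMe)(cod)]2 (1.5 mol%), 4,4'-di-tert-butyl-2,2'-bipyridine (3 mol%), B2pin2 (1.0 equiv), methyl tert-butyl ether, 60 °C
Reagents that add atoms: bis(pinacolato)diboron, CC1(C)OB(OC1(C)C)B1OC(C)(C)C(C)(C)O1
Why: sterically controlled iridium-catalysed aromatic C–H borylation should go to C5, the only C–H without an ortho substituent, and is known to tolerate the ortho-silyl triflate motif.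

**Step 5**
Reactants: 8 4-ethenylphenyl acetate
Product: 10 4-ethenylphenyl methanesulfonate, via 4-ethenylphenol 9 (not isolated)
Conditions: pyrrolidine (1.05 equiv), CH2Cl2, 0 °C to rt; then Et3N (1.5 equiv), MsCl (1.2 equiv), 0 °C
Reagents that add atoms: methanesulfonyl chloride, CS(=O)(=O)Cl
Why: aminolysis of the aryl acetate followed by O-sulfonylation of the liberated phenol in the same flask avoids isolating the polymerisation-prone vinylphenol.

**Step 6**
Reactants: 7 3-methoxy-5-(4,4,5,5-tetramethyl-1,3,2-dioxaborolan-2-yl)-2-(trimethylsilyl)phenyl trifluoromethanesulfonate; 10 4-ethenylphenyl methanesulfonate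
Product: 11 3-methoxy-5-{(E)-2-[4-(methanesulfonyloxy)phenyl]ethenyl}-2-(trimethylsilyl)phenyl trifluoromethanesulfonate
Conditions: Pd(OAc)2 (5 mol%), 2,9-dimethyl-1,10-phenanthroline (6 mol%), O2 (1 atm), N,N-dimethylacetamide, 50 °C
Reagents that add atoms: none
Why: oxidative boron-Heck reaction (transmetalation of the aryl boronate to divalent palladium, styrene insertion, β-hydride elimination, reoxidation by O2) should give the E-stilbene under base-free and fluoride-free conditions that leave the silyl triflate intact.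

**Step 7**
Reactants: 11 3-methoxy-5-{(E)-2-[4-(methanesulfonyloxy)phenyl]ethenyl}-2-(trimethylsilyl)phenyl trifluoromethanesulfonate; 5 4-[(2R,3R)-3-(3,5-dimethoxyphenyl)oxiran-2-yl]-1,2-phenylene dimethanesulfonate
Product: 15 4-[(2S,3S)-3-(3,5-dimethoxyphenyl)-4-methoxy-6-{(E)-2-[4-(methanesulfonyloxy)phenyl]ethenyl}-2,3-dihydro-1-benzofuran-2-yl]-1,2-phenylene dimethanesulfonate, via aryne 12 (not isolated), via oxiranium betaine 13 (not isolated), via benzylic zwitterion 14 (not isolated)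
Conditions: CsF (3 equiv), toluene/MeCN 3:1, 40 °C, 11 added over 6 h to 5 (2 equiv, excess recovered)
Reagents that add atoms: none
Why: Proposed new method: fluoride-triggered 1,2-elimination of 11 gives 3-methoxyaryne 12; the oxirane oxygen of 5 adds to the aryne carbon meta to the methoxy group (the future C7a of A) to give O-aryloxiranium betaine 13 with the carbanion on the carbon next to OMe (the future C3a), the oxiranium C–O bond at the 3,5-dimethoxybenzylic carbon ionises to zwitterion 14, and carbanion–carbocation recombination makes the C3a–C3 bond. The closest known reaction type is the formal insertion of arynes into the benzylic C–O bond of monoaryloxiranes to give 3-aryl-2,3-dihydrobenzofurans, whereas 1,2-diaryloxiranes, the choice between two benzylic C–O bonds and the transfer of oxirane configuration are not established. The only ring closed is the dihydrofuran ring of A, by five-membered ring closure of the 1,5-zwitterion (aryl anion onto benzylic cation), in sum a formal [3+2] annulation that expands the oxirane by the two aryne carbons. C2 is never touched and carries over the configuration of 5 (R in 5 and S in 15 only because the CIP priorities change), while the new C3 stereocentre is set trans to the C2 aryl group by substrate control, because the contact ion pair closes on the face the oxygen has just left and this is also the less hindered and more stable arrangement. The step needs regioselectivity on the aryne, secured by the methoxy group next to the triple bond (aryne distortion and inductive stabilisation of the ortho carbanion), and regioselectivity on the oxirane, secured by the two mesyloxy groups that disfavour a cation at the catechol-bearing carbon. It also needs the oxirane oxygen to win over the stilbene double bonds of 11 and 15 for the aryne, which the electron-poor character of that stilbene, slow release of the aryne and the twofold excess of 5 should secure.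

**Step 8**
Reactants: 15 4-[(2S,3S)-3-(3,5-dimethoxyphenyl)-4-methoxy-6-{(E)-2-[4-(methanesulfonyloxy)phenyl]ethenyl}-2,3-dihydro-1-benzofuran-2-yl]-1,2-phenylene dimethanesulfonate
Product: 16 4-[(2S,3S)-3-(3,5-dimethoxyphenyl)-4-methoxy-6-{(2S,3S)-3-[4-(methanesulfonyloxy)phenyl]oxiran-2-yl}-2,3-dihydro-1-benzofuran-2-yl]-1,2-phenylene dimethanesulfonate
Conditions: enantiomeric (L-sorbose-derived) Shi ketone (40 mol%), KHSO5 (as Oxone), K2CO3, Bu4NHSO4, MeCN/dimethoxymethane, aq. Na2B4O7 buffer, 0 °C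
Reagents that add atoms: potassium peroxymonosulfate, [K+].[O-]S(=O)(=O)OO
Why: Shi asymmetric epoxidation of the only alkene, in which the enantiomeric dioxirane sets both oxirane carbons as S under reagent control, the remote stereocentres of ring A having no say.

**Step 9**
Reactants: 16 4-[(2S,3S)-3-(3,5-dimethoxyphenyl)-4-methoxy-6-{(2S,3S)-3-[4-(methanesulfonyloxy)phenyl]oxiran-2-yl}-2,3-dihydro-1-benzofuran-2-yl]-1,2-phenylene dimethanesulfonate; 11 3-methoxy-5-{(E)-2-[4-(methanesulfonyloxy)phenyl]ethenyl}-2-(trimethylsilyl)phenyl trifluoromethanesulfonate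
Product: 19 4-[(2S,3S)-3-(3,5-dimethoxyphenyl)-4-methoxy-6-[(2R,3R)-4-methoxy-2-[4-(methanesulfonyloxy)phenyl]-6-{(E)-2-[4-(methanesulfonyloxy)phenyl]ethenyl}-2,3-dihydro-1-benzofuran-3-yl]-2,3-dihydro-1-benzofuran-2-yl]-1,2-phenylene dimethanesulfonate, via oxiranium betaine 17 (not isolated), via benzylic zwitterion 18 (not isolated)
Conditions: CsF (4 equiv), toluene/MeCN 3:1, 40 °C, 11 (2.5 equiv) added over 8 h to 16
Reagents that add atoms: none
Why: Proposed new method: fluoride releases from this further portion of 11 the same aryne 12 as in step 7 and the mechanism is repeated (O-attack at the aryne carbon meta to OMe to give betaine 17, ionisation to zwitterion 18, five-membered ring closure), with the closest known reaction type again the insertion of arynes into the benzylic C–O bond of monoaryloxiranes; here the benzylic carbon that carries the benzo ring of A (para alkyl, two meta oxygens) should ionise in preference to the 4-mesyloxyphenyl carbon, C2 of B keeps the oxirane configuration, and C3 is set trans to it by ion-pair collapse with retention.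

**Step 10**
Reactants: 19 4-[(2S,3S)-3-(3,5-dimethoxyphenyl)-4-methoxy-6-[(2R,3R)-4-methoxy-2-[4-(methanesulfonyloxy)phenyl]-6-{(E)-2-[4-(methanesulfonyloxy)phenyl]ethenyl}-2,3-dihydro-1-benzofuran-3-yl]-2,3-dihydro-1-benzofuran-2-yl]-1,2-phenylene dimethanesulfonate
Product: 20 4-[(2S,3S)-3-(3,5-dihydroxyphenyl)-4-hydroxy-6-[(2R,3R)-4-hydroxy-2-[4-(methanesulfonyloxy)phenyl]-6-{(E)-2-[4-(methanesulfonyloxy)phenyl]ethenyl}-2,3-dihydro-1-benzofuran-3-yl]-2,3-dihydro-1-benzofuran-2-yl]-1,2-phenylene dimethanesulfonate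
Conditions: BBr3 (12 equiv), CH2Cl2, −78 to 0 °C; then MeOH, H2O
Reagents that add atoms: none
Why: Lewis-acid cleavage of the four aryl methyl ethers (BBr3 demethylation) should spare the aryl mesylates and, because both C2 aryl groups still carry mesyloxy groups, should not ionise the benzylic C2–O bonds of the dihydrofurans, so the four stereocentres are kept.

**Step 11**
Reactants: 20 4-[(2S,3S)-3-(3,5-dihydroxyphenyl)-4-hydroxy-6-[(2R,3R)-4-hydroxy-2-[4-(methanesulfonyloxy)phenyl]-6-{(E)-2-[4-(methanesulfonyloxy)phenyl]ethenyl}-2,3-dihydro-1-benzofuran-3-yl]-2,3-dihydro-1-benzofuran-2-yl]-1,2-phenylene dimethanesulfonate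
Product: 21 4-[(2S,3S)-3-(3,5-dihydroxyphenyl)-4-hydroxy-6-[(2R,3R)-4-hydroxy-2-(4-hydroxyphenyl)-6-[(E)-2-(4-hydroxyphenyl)ethenyl]-2,3-dihydro-1-benzofuran-3-yl]-2,3-dihydro-1-benzofuran-2-yl]benzene-1,2-diol (CNP0107857.3)
Conditions: KOH (2 M aq., 12 equiv), MeOH/THF, 50 °C, argon; then 1 M HCl to pH 3
Reagents that add atoms: none
Why: hydrolysis of the four aryl sulfonate esters by attack of hydroxide at sulfur frees the phenoxides without touching any C–O bond at a stereocentre or the E-alkene.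

**Compound list**

1 | 4-bromobenzene-1,2-diol | Oc1ccc(Br)cc1O | starting material
2 | 4-bromo-1,2-phenylene dimethanesulfonate | CS(=O)(=O)Oc1ccc(Br)cc1OS(C)(=O)=O | intermediate
3 | 1-ethenyl-3,5-dimethoxybenzene | COc1cc(C=C)cc(OC)c1 | starting material
4 | 4-[(E)-2-(3,5-dimethoxyphenyl)ethenyl]-1,2-phenylene dimethanesulfonate | COc1cc(/C=C/c2ccc(OS(C)(=O)=O)c(OS(C)(=O)=O)c2)cc(OC)c1 | intermediate
5 | 4-[(2R,3R)-3-(3,5-dimethoxyphenyl)oxiran-2-yl]-1,2-phenylene dimethanesulfonate | O1[C@H](c2ccc(OS(C)(=O)=O)c(OS(C)(=O)=O)c2)[C@H]1c1cc(OC)cc(OC)c1 | intermediate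
6 | 3-methoxy-2-(trimethylsilyl)phenyl trifluoromethanesulfonate | COc1cccc(OS(=O)(=O)C(F)(F)F)c1[Si](C)(C)C | starting material
7 | 3-methoxy-5-(4,4,5,5-tetramethyl-1,3,2-dioxaborolan-2-yl)-2-(trimethylsilyl)phenyl trifluoromethanesulfonate | COc1cc(B2OC(C)(C)C(C)(C)O2)cc(OS(=O)(=O)C(F)(F)F)c1[Si](C)(C)C | intermediate
8 | 4-ethenylphenyl acetate | CC(=O)Oc1ccc(C=C)cc1 | starting material
9 | 4-ethenylphenol | Oc1ccc(C=C)cc1 | intermediate
10 | 4-ethenylphenyl methanesulfonate | CS(=O)(=O)Oc1ccc(C=C)cc1 | intermediate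
11 | 3-methoxy-5-{(E)-2-[4-(methanesulfonyloxy)phenyl]ethenyl}-2-(trimethylsilyl)phenyl trifluoromethanesulfonate | COc1cc(/C=C/c2ccc(OS(C)(=O)=O)cc2)cc(OS(=O)(=O)C(F)(F)F)c1[Si](C)(C)C | intermediate
12 | 3-methoxy-5-{(E)-2-[4-(methanesulfonyloxy)phenyl]ethenyl}benzyne (1,2-didehydrobenzene) | COC1=CC(/C=C/c2ccc(OS(C)(=O)=O)cc2)=CC#C1 | intermediate
13 | O-aryloxiranium betaine from 12 and 5 (aryl carbanion next to OMe) | COc1cc(/C=C/c2ccc(OS(C)(=O)=O)cc2)cc([O+]2[C@H](c3ccc(OS(C)(=O)=O)c(OS(C)(=O)=O)c3)[C@H]2c2cc(OC)cc(OC)c2)[c-]1 | intermediate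
14 | ring-opened zwitterion from 13 (3,5-dimethoxybenzylic cation, aryl carbanion) | COc1cc(/C=C/c2ccc(OS(C)(=O)=O)cc2)cc(O[C@H](c2ccc(OS(C)(=O)=O)c(OS(C)(=O)=O)c2)[CH+]c2cc(OC)cc(OC)c2)[c-]1 | intermediate
15 | 4-[(2S,3S)-3-(3,5-dimethoxyphenyl)-4-methoxy-6-{(E)-2-[4-(methanesulfonyloxy)phenyl]ethenyl}-2,3-dihydro-1-benzofuran-2-yl]-1,2-phenylene dimethanesulfonate | CS(=O)(=O)Oc1ccc(/C=C/c2cc(OC)c3c(c2)O[C@H](c2ccc(OS(C)(=O)=O)c(OS(C)(=O)=O)c2)[C@H]3c2cc(OC)cc(OC)c2)cc1 | intermediate
16 | 4-[(2S,3S)-3-(3,5-dimethoxyphenyl)-4-methoxy-6-{(2S,3S)-3-[4-(methanesulfonyloxy)phenyl]oxiran-2-yl}-2,3-dihydro-1-benzofuran-2-yl]-1,2-phenylene dimethanesulfonate | O1[C@@H](c2ccc(OS(C)(=O)=O)cc2)[C@@H]1c2cc(OC)c3c(c2)O[C@H](c2ccc(OS(C)(=O)=O)c(OS(C)(=O)=O)c2)[C@H]3c2cc(OC)cc(OC)c2 | intermediate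
17 | O-aryloxiranium betaine from 12 and 16 (aryl carbanion next to OMe) | COc1cc(/C=C/c2ccc(OS(C)(=O)=O)cc2)cc([O+]2[C@@H](c3ccc(OS(C)(=O)=O)cc3)[C@@H]2c2cc(OC)c3c(c2)O[C@H](c2ccc(OS(C)(=O)=O)c(OS(C)(=O)=O)c2)[C@H]3c2cc(OC)cc(OC)c2)[c-]1 | intermediate
18 | ring-opened zwitterion from 17 (benzofuran-6-yl benzylic cation, aryl carbanion) | COc1cc(/C=C/c2ccc(OS(C)(=O)=O)cc2)cc(O[C@@H](c2ccc(OS(C)(=O)=O)cc2)[CH+]c2cc(OC)c3c(c2)O[C@H](c2ccc(OS(C)(=O)=O)c(OS(C)(=O)=O)c2)[C@H]3c2cc(OC)cc(OC)c2)[c-]1 | intermediate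
19 | 4-[(2S,3S)-3-(3,5-dimethoxyphenyl)-4-methoxy-6-[(2R,3R)-4-methoxy-2-[4-(methanesulfonyloxy)phenyl]-6-{(E)-2-[4-(methanesulfonyloxy)phenyl]ethenyl}-2,3-dihydro-1-benzofuran-3-yl]-2,3-dihydro-1-benzofuran-2-yl]-1,2-phenylene dimethanesulfonate | CS(=O)(=O)Oc1ccc(/C=C/c2cc(OC)c3c(c2)O[C@@H](c2ccc(OS(C)(=O)=O)cc2)[C@@H]3c2cc(OC)c3c(c2)O[C@H](c2ccc(OS(C)(=O)=O)c(OS(C)(=O)=O)c2)[C@H]3c2cc(OC)cc(OC)c2)cc1 | intermediate
20 | 4-[(2S,3S)-3-(3,5-dihydroxyphenyl)-4-hydroxy-6-[(2R,3R)-4-hydroxy-2-[4-(methanesulfonyloxy)phenyl]-6-{(E)-2-[4-(methanesulfonyloxy)phenyl]ethenyl}-2,3-dihydro-1-benzofuran-3-yl]-2,3-dihydro-1-benzofuran-2-yl]-1,2-phenylene dimethanesulfonate | CS(=O)(=O)Oc1ccc(/C=C/c2cc(O)c3c(c2)O[C@@H](c2ccc(OS(C)(=O)=O)cc2)[C@@H]3c2cc(O)c3c(c2)O[C@H](c2ccc(OS(C)(=O)=O)c(OS(C)(=O)=O)c2)[C@H]3c2cc(O)cc(O)c2)cc1 | intermediate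
21 | 4-[(2S,3S)-3-(3,5-dihydroxyphenyl)-4-hydroxy-6-[(2R,3R)-4-hydroxy-2-(4-hydroxyphenyl)-6-[(E)-2-(4-hydroxyphenyl)ethenyl]-2,3-dihydro-1-benzofuran-3-yl]-2,3-dihydro-1-benzofuran-2-yl]benzene-1,2-diol (CNP0107857.3) | Oc1ccc(/C=C/c2cc(O)c3c(c2)O[C@@H](c2ccc(O)cc2)[C@@H]3c2cc(O)c3c(c2)O[C@H](c2ccc(O)c(O)c2)[C@H]3c2cc(O)cc(O)c2)cc1 | target

**Totals**

Total step count: 11.
Longest linear sequence: 8 steps (steps 1, 2, 3, 7, 8, 9, 10, 11; 1 → 2 → 4 → 5 → 15 → 16 → 19 → 20 → 21).

**Steps most likely to fail**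

Step 7 (key step). The aryne may be captured by fluoride, acetonitrile or a stilbene double bond instead of the weakly basic oxirane oxygen. The betaine may be diverted by proton transfer or a 1,2-hydride shift, or the wrong oxiranium C–O bond may ionise. The fallback replaces the anionic one-step annulation by a stepwise cationic ring closure; it sets out from 4 and 11 and comes back at 15. Shi epoxidation of 4 with the L-sorbose-derived ketone would give the enantiomeric oxirane 4-[(2S,3S)-3-(3,5-dimethoxyphenyl)oxiran-2-yl]-1,2-phenylene dimethanesulfonate F1. Acid-catalysed methanolysis (camphorsulfonic acid cat., MeOH, 0 °C) should open it only at the 3,5-dimethoxybenzylic carbon and give 4-[(1S,2R)-2-(3,5-dimethoxyphenyl)-1-hydroxy-2-methoxyethyl]-1,2-phenylene dimethanesulfonate F2, with the carbinol centre untouched. Separately, the triflate of 11 would be cleaved with Et4NOH (dioxane, 0 °C to rt; triflyl sulfur is attacked far faster than mesyl sulfur and the C–Si bond needs fluoride) to 3-methoxy-5-{(E)-2-[4-(methanesulfonyloxy)phenyl]ethenyl}-2-(trimethylsilyl)phenol F3. Mitsunobu etherification of F2 with F3 (PPh3, DIAD, toluene, 0 °C to rt) inverts the carbinol centre and should give 4-[(1R,2R)-2-(3,5-dimethoxyphenyl)-2-methoxy-1-(3-methoxy-5-{(E)-2-[4-(methanesulfonyloxy)phenyl]ethenyl}-2-(trimethylsilyl)phenoxy)ethyl]-1,2-phenylene dimethanesulfonate F4. TMSOTf (catalytic, CH2Cl2, −40 °C) then ionises the benzylic methyl ether, and the cation is captured at the silicon-bearing ring carbon between the two oxygens (silicon-directed ipso Friedel–Crafts ring closure, trans-selective, configuration at the methoxy carbon irrelevant), which gives 15.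

Step 9. The same processes can intervene, and in addition the electronic difference between the two benzylic carbons of 16 is smaller, so ionisation of the wrong C–O bond is more likely, and the precious oxirane is the limiting partner. The fallback is the same stepwise logic; it sets out from 15 (with phenol F3 made from 11 as above) and comes back at 19. Shi epoxidation of 15 with the D-fructose-derived ketone would give the diastereomeric oxirane 4-[(2S,3S)-3-(3,5-dimethoxyphenyl)-4-methoxy-6-{(2R,3R)-3-[4-(methanesulfonyloxy)phenyl]oxiran-2-yl}-2,3-dihydro-1-benzofuran-2-yl]-1,2-phenylene dimethanesulfonate F5. Acid-catalysed methanolysis at the benzylic carbon attached to ring A should give 4-[(2S,3S)-3-(3,5-dimethoxyphenyl)-6-{(1S,2R)-2-hydroxy-1-methoxy-2-[4-(methanesulfonyloxy)phenyl]ethyl}-4-methoxy-2,3-dihydro-1-benzofuran-2-yl]-1,2-phenylene dimethanesulfonate F6. Mitsunobu etherification with F3 (inversion) should give 4-[(2S,3S)-3-(3,5-dimethoxyphenyl)-4-methoxy-6-{(1S,2S)-1-methoxy-2-[4-(methanesulfonyloxy)phenyl]-2-(3-methoxy-5-{(E)-2-[4-(methanesulfonyloxy)phenyl]ethenyl}-2-(trimethylsilyl)phenoxy)ethyl}-2,3-dihydro-1-benzofuran-2-yl]-1,2-phenylene dimethanesulfonate F7. TMSOTf-promoted ipso Friedel–Crafts ring closure then gives 19.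

Step 6. The pinacol boronate may transmetalate slowly under base-free oxidative conditions, so that homocoupling or protodeboronation of 7 and oligomerisation of 10 take over. The fallback changes to a halide-based coupling with zerovalent palladium; it sets out from 7 and comes back at 11. Ipso-bromodeboronation of 7 with CuBr2 (3 equiv, MeOH/H2O, 80 °C) would give 5-bromo-3-methoxy-2-(trimethylsilyl)phenyl trifluoromethanesulfonate F8. Mizoroki–Heck coupling of F8 with 10 (Pd2(dba)3, P(t-Bu)3, Cy2NMe, dioxane, 70 °C; zerovalent palladium inserts into C–Br in preference to the triflate flanked by silicon) should give 11.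

**Further compounds**

F1 | step 7 | 4-[(2S,3S)-3-(3,5-dimethoxyphenyl)oxiran-2-yl]-1,2-phenylene dimethanesulfonate | O1[C@@H](c2ccc(OS(C)(=O)=O)c(OS(C)(=O)=O)c2)[C@@H]1c1cc(OC)cc(OC)c1
F2 | step 7 | 4-[(1S,2R)-2-(3,5-dimethoxyphenyl)-1-hydroxy-2-methoxyethyl]-1,2-phenylene dimethanesulfonate | O[C@@H](c1ccc(OS(C)(=O)=O)c(OS(C)(=O)=O)c1)[C@H](OC)c1cc(OC)cc(OC)c1
F3 | step 7 | 3-methoxy-5-{(E)-2-[4-(methanesulfonyloxy)phenyl]ethenyl}-2-(trimethylsilyl)phenol | COc1cc(/C=C/c2ccc(OS(C)(=O)=O)cc2)cc(O)c1[Si](C)(C)C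
F4 | step 7 | 4-[(1R,2R)-2-(3,5-dimethoxyphenyl)-2-methoxy-1-(3-methoxy-5-{(E)-2-[4-(methanesulfonyloxy)phenyl]ethenyl}-2-(trimethylsilyl)phenoxy)ethyl]-1,2-phenylene dimethanesulfonate | COc1cc(/C=C/c2ccc(OS(C)(=O)=O)cc2)cc(O[C@H](c2ccc(OS(C)(=O)=O)c(OS(C)(=O)=O)c2)[C@H](OC)c2cc(OC)cc(OC)c2)c1[Si](C)(C)C
F5 | step 9 | 4-[(2S,3S)-3-(3,5-dimethoxyphenyl)-4-methoxy-6-{(2R,3R)-3-[4-(methanesulfonyloxy)phenyl]oxiran-2-yl}-2,3-dihydro-1-benzofuran-2-yl]-1,2-phenylene dimethanesulfonate | O1[C@H](c2ccc(OS(C)(=O)=O)cc2)[C@H]1c2cc(OC)c3c(c2)O[C@H](c2ccc(OS(C)(=O)=O)c(OS(C)(=O)=O)c2)[C@H]3c2cc(OC)cc(OC)c2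
F6 | step 9 | 4-[(2S,3S)-3-(3,5-dimethoxyphenyl)-6-{(1S,2R)-2-hydroxy-1-methoxy-2-[4-(methanesulfonyloxy)phenyl]ethyl}-4-methoxy-2,3-dihydro-1-benzofuran-2-yl]-1,2-phenylene dimethanesulfonate | O[C@H](c1ccc(OS(C)(=O)=O)cc1)[C@@H](OC)c1cc(OC)c2c(c1)O[C@H](c1ccc(OS(C)(=O)=O)c(OS(C)(=O)=O)c1)[C@H]2c1cc(OC)cc(OC)c1
F7 | step 9 | 4-[(2S,3S)-3-(3,5-dimethoxyphenyl)-4-methoxy-6-{(1S,2S)-1-methoxy-2-[4-(methanesulfonyloxy)phenyl]-2-(3-methoxy-5-{(E)-2-[4-(methanesulfonyloxy)phenyl]ethenyl}-2-(trimethylsilyl)phenoxy)ethyl}-2,3-dihydro-1-benzofuran-2-yl]-1,2-phenylene dimethanesulfonate | COc1cc(/C=C/c2ccc(OS(C)(=O)=O)cc2)cc(O[C@@H](c2ccc(OS(C)(=O)=O)cc2)[C@@H](OC)c2cc(OC)c3c(c2)O[C@H](c2ccc(OS(C)(=O)=O)c(OS(C)(=O)=O)c2)[C@H]3c2cc(OC)cc(OC)c2)c1[Si](C)(C)C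
F8 | step 6 | 5-bromo-3-methoxy-2-(trimethylsilyl)phenyl trifluoromethanesulfonate | COc1cc(Br)cc(OS(=O)(=O)C(F)(F)F)c1[Si](C)(C)C
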